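**Plan**

Retrosynthesis: the two SEM acetals (on O7 and on the ring A phenol) are put back and the propenyl C=C is cut to a formyl group on ring B; then the O–aryl bond between the C8 oxygen and ring B is cut; last the C7–aryl bond to ring A, leaving a lactate-derived three-carbon aldehyde.
Enabling feature: the ether oxygen on C8 is bonded to the ring B carbon para to the propenyl-bearing carbon, so with that substituent held as CHO the same ring carbon can carry fluorine and accept an alkoxide by addition–elimination.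
Forward: the chain is joined first (ring A Grignard plus (S)-2-silyloxypropanal), the hydroxyls are differentiated so that only C8–OH is free, the acyclic O–aryl bond to ring B is made, and the propenyl group and free hydroxyls are unveiled last; no ring is formed.
Stereochemistry: C8 (S) comes from ethyl (S)-lactate and its C–O bond is never broken; C7 (R, erythro) comes from Felkin–Anh addition to the α-silyloxy aldehyde; the E alkene from the Takai–Utimoto reaction.

Key step: step 7

Remark: C7 is the benzylic carbinol carbon, C8 the methyl-bearing carbon, ring A the 4-hydroxy-3,5-dimethoxyphenyl ring, ring B the propenyl-bearing ring; SEM = 2-(trimethylsilyl)ethoxymethyl, TBS = tert-butyldimethylsilyl; the four purchased compounds (1, 4, 10, 13) are assumed commercial and the minor C7 epimer of step 4 separable by chromatography.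

**Route**

Step 1
Reactants: 1 ethyl (S)-lactate
Product: 2 ethyl (2S)-2-(TBS-oxy)propanoate
Conditions: TBSCl, imidazole, DMF, 0 °C → rt
Reagents that add atoms: tert-butyldimethylsilyl chloride (TBSCl), CC(C)(C)[Si](C)(C)Cl
Why: Imidazole-promoted silylation of a secondary alcohol (silyl ether protection) leaves the stereocenter untouched and installs the bulky, weakly coordinating group that later steers the aryl addition.

Step 2
Reactants: 2 ethyl (2S)-2-(TBS-oxy)propanoate
Product: 3 (2S)-2-(TBS-oxy)propanal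
Conditions: i-Bu2AlH (1.05 equiv), CH2Cl2, −78 °C; MeOH, then aq. KNaC4H4O6 (potassium sodium tartrate); used at once without chromatography
Reagents that add atoms: none
Why: Partial reduction of an ester by diisobutylaluminium hydride at low temperature releases the aldehyde only on work-up, so over-reduction is avoided, and the cold, directly used α-silyloxy aldehyde should keep its 2S configuration.

Step 3
Reactants: 4 4-bromo-2,6-dimethoxyphenol
Product: 5 5-bromo-1,3-dimethoxy-2-(SEM-oxy)benzene
Conditions: SEMCl, i-Pr2NEt, CH2Cl2, 0 °C → rt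
Reagents that add atoms: 2-(trimethylsilyl)ethoxymethyl chloride (SEMCl), C[Si](C)(C)CCOCCl
Why: O-alkylation of the phenol by the reactive α-chloro ether (acetal protection) gives an ether that tolerates magnesium insertion, alkoxide bases and divalent chromium and is later removed by fluoride.

Step 4
Reactants: 5 5-bromo-1,3-dimethoxy-2-(SEM-oxy)benzene; 3 (2S)-2-(TBS-oxy)propanal
Product: 7 (1R,2S)-2-(TBS-oxy)-1-[3,5-dimethoxy-4-(SEM-oxy)phenyl]propan-1-ol, via arylmagnesium bromide 6 (not isolated)
Conditions: Mg turnings, I2 (cat.), THF, reflux; then 3, THF, −78 → −40 °C; aq. NH4Cl; chromatography to remove the minor C7 epimer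
Reagents that add atoms: none
Why: Grignard addition to an α-silyloxy aldehyde under Felkin–Anh (non-chelation) control: the bulky OTBS group does not chelate magnesium in THF and lies anti to the incoming aryl group, which should therefore add mainly to the Re face and set C7 as R in a 1,2-anti (erythro) relation to the lactate-derived C8.

Step 5
Reactants: 7 (1R,2S)-2-(TBS-oxy)-1-[3,5-dimethoxy-4-(SEM-oxy)phenyl]propan-1-ol
Product: 8 (1R,2S)-2-(TBS-oxy)-1-(SEM-oxy)-1-[3,5-dimethoxy-4-(SEM-oxy)phenyl]propane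
Conditions: SEMCl (3 equiv), i-Pr2NEt, Bu4NI (cat.), CH2Cl2, 40 °C
Reagents that add atoms: 2-(trimethylsilyl)ethoxymethyl chloride (SEMCl), C[Si](C)(C)CCOCCl
Why: Acetal protection of the hindered benzylic hydroxyl with SEMCl under amine base and iodide catalysis generates no alkoxide, so the neighbouring TBS group should stay on O8.

Step 6
Reactants: 8 (1R,2S)-2-(TBS-oxy)-1-(SEM-oxy)-1-[3,5-dimethoxy-4-(SEM-oxy)phenyl]propane
Product: 9 (1R,2S)-1-[3,5-dimethoxy-4-(SEM-oxy)phenyl]-1-(SEM-oxy)propan-2-ol
Conditions: Bu4NF (1.2 equiv), THF, 0 °C → rt; aq. NH4Cl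
Reagents that add atoms: none
Why: Fluoride-induced desilylation cleaves the secondary TBS ether at room temperature, whereas SEM acetals respond to fluoride only under forcing conditions and, being acetals, cannot migrate to the liberated C8 hydroxyl.

Step 7
Reactants: 9 (1R,2S)-1-[3,5-dimethoxy-4-(SEM-oxy)phenyl]-1-(SEM-oxy)propan-2-ol; 10 4-fluoro-3,5-dimethoxybenzaldehyde
Product: 12 4-{[(1R,2S)-1-[3,5-dimethoxy-4-(SEM-oxy)phenyl]-1-(SEM-oxy)propan-2-yl]oxy}-3,5-dimethoxybenzaldehyde, via potassium C8 alkoxide 11 (not isolated)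
Conditions: KH (1.0 equiv), THF, 0 °C → rt until H2 evolution ends; then 10 (1.2 equiv), 18-crown-6, THF, 0 °C → rt
Reagents that add atoms: none
Why: Nucleophilic aromatic substitution by addition–elimination: alkoxide 11 adds to the fluorine-bearing carbon of 10, the charge of the Meisenheimer adduct is delocalised onto the para formyl oxygen, and loss of fluoride restores the arene with the new O–aryl bond. The closest known reaction type is the etherification of 4-fluorobenzaldehydes and 4-fluorobenzonitriles by preformed alkali alkoxides; the two flanking methoxy groups and the secondary alkoxide make this a slow, hindered member of that class, hence the fluoride leaving group and the crown ether. No ring is closed and no stereocenter is created: the C8–O bond is never broken, so the 8S centre is carried over with retention and the 7R centre is a spectator. Chemoselectivity rests on 9 having a single free hydroxyl, since O7 and the phenol are masked as SEM acetals that cannot migrate to the neighbouring alkoxide as a silyl ether would. Regioselectivity is fixed because 10 carries one fluorine, para to the formyl group. The alkoxide is preformed with a hydride base so that no amide base is present to attack the formyl group, and hemiacetal formation there is reversible and should drain into the irreversible substitution.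

Step 8
Reactants: 12 4-{[(1R,2S)-1-[3,5-dimethoxy-4-(SEM-oxy)phenyl]-1-(SEM-oxy)propan-2-yl]oxy}-3,5-dimethoxybenzaldehyde; 13 1,1-diiodoethane
Product: 15 2-{[(1R,2S)-1-[3,5-dimethoxy-4-(SEM-oxy)phenyl]-1-(SEM-oxy)propan-2-yl]oxy}-1,3-dimethoxy-5-[(E)-prop-1-enyl]benzene, via geminal dichromium reagent 14 (not isolated)
Conditions: CrCl2 (8 equiv), THF, 0 °C → rt
Reagents that add atoms: none
Why: Takai–Utimoto alkylidenation: divalent chromium reduces 1,1-diiodoethane to a geminal dichromium species that adds to the formyl group and eliminates through the arrangement with aryl and methyl anti, which should give the (E)-propenyl group, while the non-basic reagent leaves ethers and acetals alone.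

Step 9
Reactants: 15 2-{[(1R,2S)-1-[3,5-dimethoxy-4-(SEM-oxy)phenyl]-1-(SEM-oxy)propan-2-yl]oxy}-1,3-dimethoxy-5-[(E)-prop-1-enyl]benzene
Product: 16 (1R,2S)-2-{2,6-dimethoxy-4-[(E)-prop-1-enyl]phenoxy}-1-(4-hydroxy-3,5-dimethoxyphenyl)propan-1-ol
Conditions: Bu4NF (excess), DMPU, 4 Å MS, 50 °C; aq. NH4Cl
Reagents that add atoms: none
Why: Fluoride-triggered fragmentation of both SEM acetals (attack at silicon, loss of ethene and formaldehyde) frees the phenol and the C7 hydroxyl without breaking a bond to C7 or C8, so both stereocenters and the E alkene should be unaffected.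

**Compound list**

1 | ethyl (S)-lactate | CCOC(=O)[C@H](C)O | starting material
2 | ethyl (2S)-2-(TBS-oxy)propanoate | CCOC(=O)[C@H](C)O[Si](C)(C)C(C)(C)C | intermediate
3 | (2S)-2-(TBS-oxy)propanal | O=C[C@H](C)O[Si](C)(C)C(C)(C)C | intermediate
4 | 4-bromo-2,6-dimethoxyphenol | COc1cc(Br)cc(OC)c1O | starting material
5 | 5-bromo-1,3-dimethoxy-2-(SEM-oxy)benzene | COc1cc(Br)cc(OC)c1OCOCC[Si](C)(C)C | intermediate
6 | [3,5-dimethoxy-4-(SEM-oxy)phenyl]magnesium bromide (not isolated) | COc1cc([Mg]Br)cc(OC)c1OCOCC[Si](C)(C)C | intermediate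
7 | (1R,2S)-2-(TBS-oxy)-1-[3,5-dimethoxy-4-(SEM-oxy)phenyl]propan-1-ol | CC(C)(C)[Si](C)(C)O[C@@H](C)[C@H](O)c1cc(OC)c(OCOCC[Si](C)(C)C)c(OC)c1 | intermediate
8 | (1R,2S)-2-(TBS-oxy)-1-(SEM-oxy)-1-[3,5-dimethoxy-4-(SEM-oxy)phenyl]propane | CC(C)(C)[Si](C)(C)O[C@@H](C)[C@H](OCOCC[Si](C)(C)C)c1cc(OC)c(OCOCC[Si](C)(C)C)c(OC)c1 | intermediate
9 | (1R,2S)-1-[3,5-dimethoxy-4-(SEM-oxy)phenyl]-1-(SEM-oxy)propan-2-ol | O[C@@H](C)[C@H](OCOCC[Si](C)(C)C)c1cc(OC)c(OCOCC[Si](C)(C)C)c(OC)c1 | intermediate
10 | 4-fluoro-3,5-dimethoxybenzaldehyde | COc1cc(C=O)cc(OC)c1F | starting material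
11 | potassium (1R,2S)-1-[3,5-dimethoxy-4-(SEM-oxy)phenyl]-1-(SEM-oxy)propan-2-olate (not isolated) | [K+].[O-][C@@H](C)[C@H](OCOCC[Si](C)(C)C)c1cc(OC)c(OCOCC[Si](C)(C)C)c(OC)c1 | intermediate
12 | 4-{[(1R,2S)-1-[3,5-dimethoxy-4-(SEM-oxy)phenyl]-1-(SEM-oxy)propan-2-yl]oxy}-3,5-dimethoxybenzaldehyde | O=Cc1cc(OC)c(O[C@@H](C)[C@H](OCOCC[Si](C)(C)C)c2cc(OC)c(OCOCC[Si](C)(C)C)c(OC)c2)c(OC)c1 | intermediate
13 | 1,1-diiodoethane | CC(I)I | starting material
14 | 1,1-bis(dichlorochromio)ethane, trivalent chromium, halide ligands drawn as chloride, THF ligands omitted (not isolated) | CC([Cr](Cl)Cl)[Cr](Cl)Cl | intermediate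
15 | 2-{[(1R,2S)-1-[3,5-dimethoxy-4-(SEM-oxy)phenyl]-1-(SEM-oxy)propan-2-yl]oxy}-1,3-dimethoxy-5-[(E)-prop-1-enyl]benzene | C/C=C/c1cc(OC)c(O[C@@H](C)[C@H](OCOCC[Si](C)(C)C)c2cc(OC)c(OCOCC[Si](C)(C)C)c(OC)c2)c(OC)c1 | intermediate
16 | (1R,2S)-2-{2,6-dimethoxy-4-[(E)-prop-1-enyl]phenoxy}-1-(4-hydroxy-3,5-dimethoxyphenyl)propan-1-ol | C/C=C/c1cc(OC)c(O[C@@H](C)[C@H](O)c2cc(OC)c(O)c(OC)c2)c(OC)c1 | target

**Summary**

Total step count: 9. Longest linear sequence: 8 steps (steps 1, 2, 4, 5, 6, 7, 8, 9 from ethyl (S)-lactate); step 3 is the one-step branch to the ring A bromide.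

**Steps most likely to fail**

Step 7. The substitution may be too slow at the doubly ortho-substituted C–F carbon. The alkoxide could then be consumed by reversible addition to the formyl group or by hydride transfer from the C8 alkoxide to the aldehyde, which would cost conversion and the C8 centre. The fallback changes the activating group to a nitrile, which can neither form a hemiacetal nor accept hydride. It sets out from 9 and 10 and comes back at 12. Aldehyde 10 is converted by I2 and aqueous NH3 in THF into 4-fluoro-3,5-dimethoxybenzonitrile F1. Alkoxide 11, made from 9 with KH as before, is arylated with F1 in THF with 18-crown-6 at rt to 50 °C. This should give 4-{[(1R,2S)-1-[3,5-dimethoxy-4-(SEM-oxy)phenyl]-1-(SEM-oxy)propan-2-yl]oxy}-3,5-dimethoxybenzonitrile F2. Reduction with i-Bu2AlH in toluene at −78 °C and mild aqueous hydrolysis of the aldimine then delivers 12.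

Step 4. Facial selectivity in the aryl addition may be insufficient through partial chelation by magnesium, and the α-silyloxy aldehyde may partly epimerise before it reacts. The fallback sets C7 by catalyst-controlled ketone reduction instead of substrate-controlled addition. It sets out from 2 and comes back at 7. Ester 2 is converted with MeNH(OMe)·HCl and i-PrMgCl in THF at −20 °C into (2S)-2-(TBS-oxy)-N-methoxy-N-methylpropanamide F3. Addition of Grignard 6 in THF at 0 °C should give (2S)-2-(TBS-oxy)-1-[3,5-dimethoxy-4-(SEM-oxy)phenyl]propan-1-one F4 without enolisation, because the ketone is released only on work-up. Asymmetric transfer hydrogenation with RuCl[(S,S)-TsDPEN](p-cymene) in HCO2H/Et3N at rt is expected to deliver hydride to the face that gives the (1R) carbinol 7. The descriptor is R because the C8 branch outranks the aryl group.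

Step 9. Cleavage of the hindered secondary SEM acetal at C7 may be incomplete under fluoride, and the benzylic carbon may degrade by phenoxide-assisted ionisation at the temperature required. The fallback protects O7 as a tetrahydropyranyl acetal, removable by mild acid, so that no forcing fluoride step is needed. It sets out from 7 and comes back at 16.
- Alcohol 7 with 3,4-dihydro-2H-pyran and catalytic pyridinium p-toluenesulfonate in CH2Cl2 should give (1R,2S)-2-(TBS-oxy)-1-(tetrahydropyran-2-yloxy)-1-[3,5-dimethoxy-4-(SEM-oxy)phenyl]propane F5, as a mixture of acetal epimers.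
- Bu4NF in THF frees (1R,2S)-1-[3,5-dimethoxy-4-(SEM-oxy)phenyl]-1-(tetrahydropyran-2-yloxy)propan-2-ol F6.
- KH in THF gives its potassium alkoxide F7, which is arylated with 10 as in step 7 to give 4-{[(1R,2S)-1-[3,5-dimethoxy-4-(SEM-oxy)phenyl]-1-(tetrahydropyran-2-yloxy)propan-2-yl]oxy}-3,5-dimethoxybenzaldehyde F8.
- Takai–Utimoto olefination with 13 and CrCl2 (through 14) gives 2-{[(1R,2S)-1-[3,5-dimethoxy-4-(SEM-oxy)phenyl]-1-(tetrahydropyran-2-yloxy)propan-2-yl]oxy}-1,3-dimethoxy-5-[(E)-prop-1-enyl]benzene F9.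
- Pyridinium p-toluenesulfonate in EtOH at 45 °C removes the acetal while the ring A oxygen is still capped, giving (1R,2S)-2-{2,6-dimethoxy-4-[(E)-prop-1-enyl]phenoxy}-1-[3,5-dimethoxy-4-(SEM-oxy)phenyl]propan-1-ol F10.
- The aryl SEM ether, the easier of the two to cleave, is removed with Bu4NF in THF at rt to 50 °C to reach 16.

**Further compounds**

F1 | step 7 | 4-fluoro-3,5-dimethoxybenzonitrile | COc1cc(C#N)cc(OC)c1F
F2 | step 7 | 4-{[(1R,2S)-1-[3,5-dimethoxy-4-(SEM-oxy)phenyl]-1-(SEM-oxy)propan-2-yl]oxy}-3,5-dimethoxybenzonitrile | N#Cc1cc(OC)c(O[C@@H](C)[C@H](OCOCC[Si](C)(C)C)c2cc(OC)c(OCOCC[Si](C)(C)C)c(OC)c2)c(OC)c1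
F3 | step 4 | (2S)-2-(TBS-oxy)-N-methoxy-N-methylpropanamide | CON(C)C(=O)[C@H](C)O[Si](C)(C)C(C)(C)C
F4 | step 4 | (2S)-2-(TBS-oxy)-1-[3,5-dimethoxy-4-(SEM-oxy)phenyl]propan-1-one | CC(C)(C)[Si](C)(C)O[C@@H](C)C(=O)c1cc(OC)c(OCOCC[Si](C)(C)C)c(OC)c1
F5 | step 9 | (1R,2S)-2-(TBS-oxy)-1-(tetrahydropyran-2-yloxy)-1-[3,5-dimethoxy-4-(SEM-oxy)phenyl]propane | CC(C)(C)[Si](C)(C)O[C@@H](C)[C@H](OC1CCCCO1)c2cc(OC)c(OCOCC[Si](C)(C)C)c(OC)c2
F6 | step 9 | (1R,2S)-1-[3,5-dimethoxy-4-(SEM-oxy)phenyl]-1-(tetrahydropyran-2-yloxy)propan-2-ol | O[C@@H](C)[C@H](OC1CCCCO1)c2cc(OC)c(OCOCC[Si](C)(C)C)c(OC)c2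
F7 | step 9 | potassium (1R,2S)-1-[3,5-dimethoxy-4-(SEM-oxy)phenyl]-1-(tetrahydropyran-2-yloxy)propan-2-olate | [K+].[O-][C@@H](C)[C@H](OC1CCCCO1)c2cc(OC)c(OCOCC[Si](C)(C)C)c(OC)c2
F8 | step 9 | 4-{[(1R,2S)-1-[3,5-dimethoxy-4-(SEM-oxy)phenyl]-1-(tetrahydropyran-2-yloxy)propan-2-yl]oxy}-3,5-dimethoxybenzaldehyde | O=Cc1cc(OC)c(O[C@@H](C)[C@H](OC2CCCCO2)c3cc(OC)c(OCOCC[Si](C)(C)C)c(OC)c3)c(OC)c1
F9 | step 9 | 2-{[(1R,2S)-1-[3,5-dimethoxy-4-(SEM-oxy)phenyl]-1-(tetrahydropyran-2-yloxy)propan-2-yl]oxy}-1,3-dimethoxy-5-[(E)-prop-1-enyl]benzene | C/C=C/c1cc(OC)c(O[C@@H](C)[C@H](OC2CCCCO2)c3cc(OC)c(OCOCC[Si](C)(C)C)c(OC)c3)c(OC)c1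
F10 | step 9 | (1R,2S)-2-{2,6-dimethoxy-4-[(E)-prop-1-enyl]phenoxy}-1-[3,5-dimethoxy-4-(SEM-oxy)phenyl]propan-1-ol | C/C=C/c1cc(OC)c(O[C@@H](C)[C@H](O)c2cc(OC)c(OCOCC[Si](C)(C)C)c(OC)c2)c(OC)c1
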